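## Structural features

The target is a cis-fused 3,7-dioxabicyclo[3.3.0]octan-2-one. A γ-lactone ring (C1, C2, O3, C4, C5) and a tetrahydrofuran ring (C1, C5, C6, O7, C8) share the C1–C5 bond; C4 carries the 4-hydroxy-3,5-dimethoxyphenyl (syringyl) ring and C8 the 3,4-dihydroxyphenyl (catechol) ring. C4, C5, C1 and C8 are four contiguous stereocentres (4S,5S,1R,8S in this numbering; 3S,3aS,6aR,6S in furo[3,4-c]furanone numbering). H4, H5, H1 and H8 all lie on one face, so both aryl groups sit on the concave face of the bicycle. This all-cis arrangement is the crowded, thermodynamically less favoured one, so it must be made under kinetic control and never equilibrated afterwards. The fragile groups are these: C4–O3 and C8–O7 are benzylic C–O bonds para to a free phenol, open to quinone-methide ionisation in base, cation formation in acid and hydrogenolysis. C1 is enolisable with O7 in the β position, so ring opening by elimination and re-closure would invert C8. The lactone is open to nucleophiles and the catechol is easily oxidised. The real difficulty is therefore not the skeleton but placing two endo aryl groups with the right absolute configuration and unmasking three phenols without disturbing them. The key step exploits three facts: C1 lies between the carbonyl C2 and the (former ketone) carbon C8, O3–C4 is an ester bond to a benzylic carbon, and C5–C6 can be carried as an alkyne. One oxidation at C1 can then close both rings as a flat furan-fused lactone, which leaves C4 as the only stereocentre to steer a later face-selective hydrogenation.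

## Logic of the disconnections

16 ⇒ 15. The three phenolic O–H bonds are traced back to O–acetyl bonds. The phenols must be inert to trivalent manganese and to hydrogenation, and an acetoxy group para to C4 or C8 is a much weaker donor than a hydroxy group, so the benzylic C–O bonds do not ionise on the way. Nothing is gained in skeleton, but every earlier intermediate becomes robust. The demand on the forward step is cleavage of three aryl esters near neutral pH without opening the lactone or epimerising C8 or C4.

15 ⇒ 13 (through 14). The C–H bonds at C5, C6, C1 and C8 are removed, which is a retro-hydrogenation to the aromatic furan. The all-cis array is exactly what syn addition to one face produces, and that face is dictated by the aryl group on C4. Three of the four stereocentres disappear and 13 has a single one. The forward step must saturate the furan completely, including the tetrasubstituted C1=C8 bond of 14, from the face opposite the C4 aryl group, without hydrogenolysis of C4–O3 or C8–O7 and without arene reduction.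

13 ⇒ 12. C1–C5 and O7–C6 are cut. C1 is the carbon between two carbonyl groups and C5–C6 becomes an alkyne, so one oxidation at C1 can form both bonds. Both rings open and an acyclic ester with one stereocentre remains. The forward step must generate the radical only at C1, attack the internal alkyne carbon, close the second ring through oxygen and not through the aroyl ring, and leave C4 intact in warm acid.

12 ⇒ 5 + 10 (through 11). The ester bond O3–C2 is cut. It is the only heteroatom link between the two aryl halves, and acylation through 11 needs neither base nor coupling reagent. Two fragments of similar size result. The forward step must be neutral, and 5 must already be the terminal alkyne in high enantiomeric purity.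

10 ⇒ 8 + 9, then 8 ⇒ 7 ⇒ 6. The C8–C1 bond is cut as acylation of an active methylene, followed by functional-group interconversion back to 6. The demand is that activation of the acid and the acylation leave the aryl acetates alone.

5 ⇒ 4 ⇒ 2 + 3, then 2 ⇒ 1. The C6–Si bond is restored, and then C4–C5 is cut as addition of an alkynyl nucleophile to an aldehyde; this is where C4 is set. An aldehyde is chosen over a ketone because its two faces differ by H against aryl. Reduction of the corresponding aryl alkynyl ketone would have to distinguish an unhindered aryl group from an alkynyl group, which transfer hydrogenation does poorly. The forward steps need high enantioselectivity, zinc reagents that spare the aryl acetate, and a neutral desilylation.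

## Other disconnections considered

Alternative 1: The cut is C4–C5, with O3–C6 as a temporary second bond. Irradiation near 350 nm of aldehyde 2 with the 8-phenylmenthyl 3-furoate A1 (auxiliary of the enantiomeric series that gives S at C4) would add the excited formyl group across the unsubstituted furan double bond (Paternò–Büchi reaction) and give the exo-aryl oxetane A2.
- In its favour: aldehyde 2 is used as such and no oxidant or metal is needed. The exo preference translates, once the oxetane is re-opened, into the C4 aryl group and C6 being cis on the future lactone, as the target requires. The auxiliary alkoxide would be the leaving group of the lactonisation and needs no separate removal. On the relative configuration of C4 and C5 this plan is the better one, since the chosen route leaves C5 to a late hydrogenation.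
- Against it: the triplet aldehyde must choose the unsubstituted double bond over the ester-bearing one, although the biradical from attack next to the ester is the more stabilised. The auxiliary is four atoms from the reacting bond, so the absolute configuration would rest on weak facial control, where the chosen route uses a catalytic alkynylation. C6 leaves the key step as an acetal carbon and must be reduced (silane, Lewis acid) while O3 is released onto a hindered ester, giving at best the enol ether lactone A3. A3 still has no aryl group at C8, so a metalation or C–H arylation must precede the final hydrogenation.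
- Comparison: both plans end with syn hydrogenation of a C1=C8 enol ether and are equal on the C1/C8 problem. The step count (ester formation, photoreaction, reductive opening with lactonisation, arylation, hydrogenation, deprotection) is about equal, but three steps have uncertain selectivity where the chosen route has one.

Alternative 2: The cut runs through C4–C5 and O3–C2, so the lactone ring is made first from two aldehydes. A chiral N-mesityl triazolium-derived carbene with DBU would turn (E)-4-silyloxybut-2-enal A5 into a homoenolate whose β-carbon (C5) adds to silylated syringaldehyde A4. The alkoxide then acylates the acyl azolium and releases the catalyst, giving the cis lactone A6.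
- In its favour: it is catalytic and metal-free, creates C4 and C5 together in the cis relationship of the target, and reaches a lactone with two stereocentres in about three steps. In directness to the lactone, in step economy and in setting C5 before any hydrogenation it is the better plan.
- Against it: homoenolate additions to simple aryl aldehydes tend to give modest cis selectivity and catalyst-dependent enantioselectivity. A β-alkyl enal with a γ-oxygen is a less willing homoenolate precursor than a cinnamaldehyde and can lose silanolate from the extended enol. More seriously, the tetrahydrofuran ring must still be built by an aldol reaction at C1 and closure of O7 onto C8. An enolate of A6 reacts anti to the C5 substituent, the wrong relationship for a cis ring fusion. Closure at C8 through a benzylic cation or quinone methide should place the catechol ring on the convex face, the opposite of the target.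
- Comparison: the chosen plan reaches the concave aryl group at C8 kinetically, by syn delivery of hydrogen, which no polar ring closure offers. The alternative is the better on the lactone half and the poorer on the C8 half, and for an all-cis target the C8 half decides.

Alternative 3: The cut takes O7–C8, C1–C5 and O3–C2 in one operation. The sodium alkoxide (NaH, THF) of the (2R,3R)-epoxy alcohol A7 would add to C8 of the aryl propiolate A8. The vinyl anion (allenolate) at C1 would open the epoxide at C5 with inversion (5-exo), and the freed C4 alkoxide would close the lactone on the ester, giving the bicyclic enol ether A9.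
- In its favour: it is the most convergent plan (three bonds, two rings, two fragments of equal size) and needs no oxidant. C4 and C5 come from a Ti(OiPr)4/tartrate epoxidation of an allylic alcohol, whose sense and level of enantiocontrol are more dependable than the aldehyde alkynylation of step 2. On absolute configuration and on C5 it is the better plan.
- Against it: an alkoxide adding to a propiolate normally ends by protonation of the vinyl anion, so epoxide opening must outrun proton transfer. The epoxy alkoxide can undergo Payne rearrangement under NaH. C4 is a benzylic epoxide carbon with a para-alkoxy aryl group and is the electronically preferred site of attack, even if ring size favours C5. The alkoxide medium rules out acetates, so benzyl ethers would have to be removed by hydrogenolysis in a molecule with two benzylic C–O bonds in the core.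
- Comparison: A9 is the tribenzyl counterpart of 14, so both plans meet at the same convex-face reduction of C1=C8 and are equal there. The step count (about four steps to A7, three to A8, cascade, reduction, debenzylation) is equal. The chosen plan gives up some convergence and the better enantioselective step in exchange for a ring closure whose regiochemistry is enforced by the tether and protecting groups that come off without hydrogen.

Key step: step 8

Remark (assumption): the (S,S)-ligand of step 2 is assumed, by analogy with related aryl aldehydes, to send the alkynyl group to the Si face; if a first run shows the opposite sense, the (R,R)-ligand is used and nothing else changes.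

Remark (structures): 12 and 13 carry C4 in the same spatial arrangement as 16 and need no correction; only the CIP label of C4 alternates (R in 4, S in 5 and 12, R in 13, S in 14, 15 and 16) because the ranking of its carbon substituents changes.

## Route

Step 1
Reactants: 1 syringaldehyde (4-hydroxy-3,5-dimethoxybenzaldehyde)
Product: 2 4-formyl-2,6-dimethoxyphenyl acetate
Conditions: Ac2O, pyridine, CH2Cl2, 0 °C to rt
Reagents that add atoms: acetic anhydride, CC(=O)OC(C)=O
Why: Pyridine-mediated O-acetylation of a phenol; the acetate blocks phenol oxidation and weakens the para oxygen as a donor, which matters later for the integrity of C4.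

Step 2
Reactants: 2 4-formyl-2,6-dimethoxyphenyl acetate; 3 trimethylsilylacetylene
Product: 4 (R)-4-[1-hydroxy-3-(trimethylsilyl)prop-2-yn-1-yl]-2,6-dimethoxyphenyl acetate
Conditions: (S,S)-ProPhenol (10 mol%), Me2Zn (3 equiv), Ph3P=O (20 mol%), toluene, 0 to 4 °C; aq. NH4Cl
Reagents that add atoms: none
Why: Catalytic enantioselective alkynylation of an aromatic aldehyde: Me2Zn metalates 3 and the alkynylzinc is delivered inside the dinuclear zinc–ProPhenol complex to the Si face of the formyl group, which sets the future C4 (labelled R here because the silylalkynyl group outranks the aryl group). Dialkyl- and alkynylzinc species do not add to esters, and the aryl acetate is further shielded by its two ortho methoxy groups. An aldehyde is preferred to an aryl alkynyl ketone as the prochiral substrate because its faces differ by H against aryl, whereas a ketone reduction would have to tell an unhindered aryl group from an alkynyl group.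

Step 3
Reactants: 4 (R)-4-[1-hydroxy-3-(trimethylsilyl)prop-2-yn-1-yl]-2,6-dimethoxyphenyl acetate
Product: 5 (S)-4-(1-hydroxyprop-2-yn-1-yl)-2,6-dimethoxyphenyl acetate
Conditions: AgNO3 (10 mol%), acetone/H2O, rt, dark
Reagents that add atoms: none
Why: Silver-catalysed protodesilylation: AgNO3 converts the C–Si bond into a silver acetylide that water protonates, under neutral conditions that spare the aryl acetate (carbonate in methanol or unbuffered fluoride would not). C4 is not touched; its label becomes S only through the change in CIP ranking.

Step 4
Reactants: 6 3,4-dihydroxybenzoic acid
Product: 7 3,4-diacetoxybenzoic acid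
Conditions: Ac2O, pyridine, 0 °C to rt; H2O, then 1 M HCl
Reagents that add atoms: acetic anhydride, CC(=O)OC(C)=O
Why: O-Acetylation of both catechol hydroxyl groups; the aqueous work-up returns the carboxyl group as the free acid.

Step 5
Reactants: 7 3,4-diacetoxybenzoic acid
Product: 8 3,4-diacetoxybenzoyl chloride
Conditions: (COCl)2, DMF (cat.), CH2Cl2, 0 °C to rt
Reagents that add atoms: oxalyl chloride, O=C(Cl)C(Cl)=O
Why: DMF-catalysed (Vilsmeier-type) conversion of the acid into the acid chloride under non-nucleophilic conditions that leave the aryl acetates intact; the crude chloride is used directly.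

Step 6
Reactants: 8 3,4-diacetoxybenzoyl chloride; 9 Meldrum's acid (2,2-dimethyl-1,3-dioxane-4,6-dione)
Product: 10 5-[(3,4-diacetoxyphenyl)(hydroxy)methylidene]-2,2-dimethyl-1,3-dioxane-4,6-dione
Conditions: pyridine (2.2 equiv), CH2Cl2, 0 °C to rt; cold 1 M HCl wash
Reagents that add atoms: none
Why: C-Acylation of the acidic methylene of Meldrum's acid by the aroyl chloride with pyridine as base forms the C8–C1 bond and gives the enolised acyl Meldrum's acid, a storable precursor of the aroylketene.

Step 7
Reactants: 10 5-[(3,4-diacetoxyphenyl)(hydroxy)methylidene]-2,2-dimethyl-1,3-dioxane-4,6-dione (1.2 equiv); 5 (S)-4-(1-hydroxyprop-2-yn-1-yl)-2,6-dimethoxyphenyl acetate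
Product: 12 (S)-1-(4-acetoxy-3,5-dimethoxyphenyl)prop-2-yn-1-yl 3-(3,4-diacetoxyphenyl)-3-oxopropanoate, via aroylketene 11 (not isolated)
Conditions: toluene, 90 °C
Reagents that add atoms: none
Why: Thermal cycloreversion of 10 expels acetone and CO2 and gives aroylketene 11, which the secondary alcohol traps at the ketene carbon to form the β-keto ester (O3–C2 bond). No base or coupling reagent is present, so neither the acetates nor C4 are at risk.

Step 8
Reactants: 12 (S)-1-(4-acetoxy-3,5-dimethoxyphenyl)prop-2-yn-1-yl 3-(3,4-diacetoxyphenyl)-3-oxopropanoate
Product: 13 (3R)-3-(4-acetoxy-3,5-dimethoxyphenyl)-6-(3,4-diacetoxyphenyl)-1H,3H-furo[3,4-c]furan-1-one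
Conditions: Mn(OAc)3·2H2O (2.5 equiv), Cu(OAc)2·H2O (1.0 equiv), degassed AcOH (0.03 M), 60 °C
Reagents that add atoms: none
Why: Proposed new method: enolisation of the doubly activated C1 methylene and ligand exchange give the trivalent-manganese enolate of 12, and inner-sphere electron transfer releases Mn(OAc)2 and the electrophilic C1 radical; the closest known reaction types are the Mn(OAc)3-mediated furan annulation of 1,3-dicarbonyl compounds with alkynes and the Mn(OAc)3/Cu(OAc)2 cyclisation of unsaturated β-keto esters and malonates to fused lactones, whereas joining the two through a propargyl ester tether has not been shown. The tether C2–O3–C4 lets C1 reach only the internal alkyne carbon, so the lactone ring closes by 5-exo-dig attack (C1–C5) and leaves a σ-vinyl radical on the terminal carbon C6. C6 then lies next to the aroyl oxygen, and the furan ring closes through O7–C6 either by direct attack of the vinyl radical on the carbonyl oxygen (formally 5-endo-trig, giving a benzylic α-oxy radical at C8 that divalent copper oxidises to the oxocarbenium ion) or by capture of the vinyl radical by Cu(OAc)2 and C–O reductive elimination from the trivalent organocopper enolate; loss of the C1 proton aromatises the ring in both cases. Two oxidising equivalents are consumed, and the monovalent copper formed is returned to divalent copper by Mn(OAc)3. No stereocentre is created, because C1, C5 and C8 end up trigonal, and no bond to C4 is made or broken, so 13 carries C4 unchanged (its label is R only because the furan carbon now outranks the aryl carbon). The step needs regiocontrol, which the tether supplies; closure on oxygen and not on the ortho carbon of the aroyl ring, which the five-membered geometry and fast copper capture should favour; and configurational integrity at C4, which the electron-poor acetoxyaryl group protects by disfavouring ionisation of the benzylic ester in warm acetic acid. Degassing suppresses copper-mediated oxidative coupling of the terminal alkyne, and 13 has no enolisable hydrogen left, so over-oxidation is not expected.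

Step 9
Reactants: 13 (3R)-3-(4-acetoxy-3,5-dimethoxyphenyl)-6-(3,4-diacetoxyphenyl)-1H,3H-furo[3,4-c]furan-1-one
Product: 15 (3S,3aS,6S,6aR)-3-(4-acetoxy-3,5-dimethoxyphenyl)-6-(3,4-diacetoxyphenyl)tetrahydro-1H,3H-furo[3,4-c]furan-1-one, via dihydrofuran lactone 14 (not isolated)
Conditions: H2 (10 bar), 5% Rh/Al2O3, EtOAc, rt
Reagents that add atoms: none
Why: Heterogeneous syn hydrogenation of a furan: flat 13 binds to the metal through the face opposite the C4 aryl group, the enol ether bond C5=C6 is saturated first (14), and the remaining C1=C8 bond is then reduced from the same, now convex, face. All new hydrogens therefore end up cis to H4, which sets C5 (S), C1 (R) and C8 (S) and places both aryl groups on the concave face. Rh on alumina is chosen because it saturates furans under mild conditions while being a poor catalyst for hydrogenolysis of benzylic C–O bonds.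

Step 10
Reactants: 15 (3S,3aS,6S,6aR)-3-(4-acetoxy-3,5-dimethoxyphenyl)-6-(3,4-diacetoxyphenyl)tetrahydro-1H,3H-furo[3,4-c]furan-1-one
Product: 16 (3S,3aS,6S,6aR)-6-(3,4-dihydroxyphenyl)-3-(4-hydroxy-3,5-dimethoxyphenyl)tetrahydro-1H,3H-furo[3,4-c]furan-1-one (target)
Conditions: N2H4·HOAc (3.6 equiv), DMF, 0 °C to rt; pH 5 buffer work-up
Reagents that add atoms: none
Why: Hydrazinolysis of phenolic acetates: aryl esters are far better acyl donors than the hindered bicyclic γ-lactone, and the acetate buffer keeps the medium near neutral. No phenoxide therefore builds up to expel O3 or O7 as a quinone methide and C1 is not enolised, so no stereocentre is touched.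

## Compound list

1 | syringaldehyde (4-hydroxy-3,5-dimethoxybenzaldehyde) | COc1cc(C=O)cc(OC)c1O | starting material
2 | 4-formyl-2,6-dimethoxyphenyl acetate | COc1cc(C=O)cc(OC)c1OC(C)=O | intermediate
3 | trimethylsilylacetylene | C#C[Si](C)(C)C | starting material
4 | (R)-4-[1-hydroxy-3-(trimethylsilyl)prop-2-yn-1-yl]-2,6-dimethoxyphenyl acetate | COc1cc([C@H](C#C[Si](C)(C)C)O)cc(OC)c1OC(C)=O | intermediate
5 | (S)-4-(1-hydroxyprop-2-yn-1-yl)-2,6-dimethoxyphenyl acetate | COc1cc([C@H](C#C)O)cc(OC)c1OC(C)=O | intermediate
6 | 3,4-dihydroxybenzoic acid | OC(=O)c1ccc(O)c(O)c1 | starting material
7 | 3,4-diacetoxybenzoic acid | CC(=O)Oc1ccc(C(=O)O)cc1OC(C)=O | intermediate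
8 | 3,4-diacetoxybenzoyl chloride | CC(=O)Oc1ccc(C(=O)Cl)cc1OC(C)=O | intermediate
9 | Meldrum's acid (2,2-dimethyl-1,3-dioxane-4,6-dione) | CC1(C)OC(=O)CC(=O)O1 | starting material
10 | 5-[(3,4-diacetoxyphenyl)(hydroxy)methylidene]-2,2-dimethyl-1,3-dioxane-4,6-dione | CC(=O)Oc1ccc(C(O)=C2C(=O)OC(C)(C)OC2=O)cc1OC(C)=O | intermediate
11 | (3,4-diacetoxybenzoyl)ketene [4-(3-oxoprop-2-enoyl)-1,2-phenylene diacetate] | CC(=O)Oc1ccc(C(=O)C=C=O)cc1OC(C)=O | intermediate
12 | (S)-1-(4-acetoxy-3,5-dimethoxyphenyl)prop-2-yn-1-yl 3-(3,4-diacetoxyphenyl)-3-oxopropanoate | COc1cc([C@H](C#C)OC(=O)CC(=O)c2ccc(OC(C)=O)c(OC(C)=O)c2)cc(OC)c1OC(C)=O | intermediate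
13 | (3R)-3-(4-acetoxy-3,5-dimethoxyphenyl)-6-(3,4-diacetoxyphenyl)-1H,3H-furo[3,4-c]furan-1-one | COc1cc([C@H]2OC(=O)c3c2coc3-c2ccc(OC(C)=O)c(OC(C)=O)c2)cc(OC)c1OC(C)=O | intermediate
14 | (3S,3aS)-3-(4-acetoxy-3,5-dimethoxyphenyl)-6-(3,4-diacetoxyphenyl)-3a,4-dihydro-1H,3H-furo[3,4-c]furan-1-one | COc1cc([C@H]2OC(=O)C3=C(c4ccc(OC(C)=O)c(OC(C)=O)c4)OC[C@@H]23)cc(OC)c1OC(C)=O | intermediate
15 | (3S,3aS,6S,6aR)-3-(4-acetoxy-3,5-dimethoxyphenyl)-6-(3,4-diacetoxyphenyl)tetrahydro-1H,3H-furo[3,4-c]furan-1-one | COc1cc([C@H]2OC(=O)[C@@H]3[C@H]2CO[C@@H]3c2ccc(OC(C)=O)c(OC(C)=O)c2)cc(OC)c1OC(C)=O | intermediate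
16 | (3S,3aS,6S,6aR)-6-(3,4-dihydroxyphenyl)-3-(4-hydroxy-3,5-dimethoxyphenyl)tetrahydro-1H,3H-furo[3,4-c]furan-1-one (CNP0224550.1) | COc1cc([C@H]2OC(=O)[C@@H]3[C@H]2CO[C@@H]3c2ccc(O)c(O)c2)cc(OC)c1O | target

## Step count and least certain steps

Total: 10 steps. Longest linear sequence: 7 steps (steps 1, 2, 3, 7, 8, 9, 10 from 1; equally steps 4 to 10 from 6).

Step 8 (key step, new method). Three processes are most likely to go wrong.
- The ester prefers its extended rotamer, in which C1 and C5 are far apart. Ring closure of the tethered radical may therefore be slow, letting intermolecular coupling or acetoxylation of the manganese enolate radical compete.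
- The vinyl radical at C6 may abstract hydrogen from the solvent before it closes, stopping at the exo-methylene lactone. A further oxidation cycle at C1 could still carry this on to 13, which is why excess Mn(OAc)3 is used. The vinyl radical may also close on the ortho carbon of the aroyl ring instead of the oxygen.
- Partial ionisation of the benzylic ester in warm acid would erode the configuration at C4.

The fallback sets out from 12 and comes back at 13 by known chemistry. Diazo transfer to C1 (4-acetamidobenzenesulfonyl azide, Et3N, MeCN, 0 °C) should give (S)-1-(4-acetoxy-3,5-dimethoxyphenyl)prop-2-yn-1-yl 2-diazo-3-(3,4-diacetoxyphenyl)-3-oxopropanoate F1. Rh2(OAc)4 (1 to 2 mol%) in benzene at 80 °C then generates the divalent-rhodium carbenoid at C1, which adds to the tethered alkyne (C1–C5). The resulting vinyl carbenoid at C6 is trapped by the aroyl oxygen (O7–C6) to give 13. This carbenoid–alkyne–carbonyl cascade is established for propargyl 2-diazo-3-oxoalkanoates and gives this furo[3,4-c]furanone ring system. It forms the same two bonds without an oxidant and at neutral pH.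

Step 9. The most likely failures are stalling at 14, because the remaining C1=C8 bond is a tetrasubstituted vinylogous carbonate; hydrogenolysis of C4–O3 while C4 is still flanked by an aryl ring and a furan; and saturation of an arene ring if pressure or time is raised to force completion. The fallback sets out from 14 and comes back at 15. The hydrogenation is stopped at 14 (1 bar H2, same catalyst), and 14 is isolated and reduced by ionic hydrogenation (Et3SiH, CF3CO2H, CH2Cl2, −20 to 0 °C). Protonation at C1 can only give the cis-fused oxocarbenium ion at C8, and hydride then enters from the convex face, which is the same stereochemical outcome as surface hydrogenation. This fallback makes no compound outside the list (F0).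

Step 2. The most likely failures are insufficient enantioselectivity with this particular aldehyde, or acetyl migration from the aryl acetate to the zinc alkoxide of the product during the long reaction time. The fallback sets out from 2 and comes back at 5, replacing catalyst control by enzyme control. HC≡CMgBr (THF, −78 °C, cold quench) should give racemic 4-(1-hydroxyprop-2-yn-1-yl)-2,6-dimethoxyphenyl acetate F2. Kinetic resolution with immobilised lipase CAL-B and vinyl acetate (MTBE, 30 °C, to just over half conversion) should acetylate the R enantiomer, in which the aryl ring is the large and the ethynyl group the medium substituent. This gives (R)-1-(4-acetoxy-3,5-dimethoxyphenyl)prop-2-yn-1-yl acetate F3 and leaves (S)-5, which is separated by chromatography. The price is half of the material; the silyl group and step 3 are no longer needed.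

Step 10. The most likely failures are epimerisation at C8, either by enolisation at C1 with loss and re-addition of O7, or by quinone-methide ionisation once the para phenol is free; and hydrazinolysis of the lactone. The fallback sets out from 13 and comes back at 16 by reversing the order of the last two operations. Hydrazine acetate in DMF is applied to flat 13, where C5, C1 and C8 are not yet stereocentres, to give (3R)-6-(3,4-dihydroxyphenyl)-3-(4-hydroxy-3,5-dimethoxyphenyl)-1H,3H-furo[3,4-c]furan-1-one F4. The neutral hydrogenation (H2, 5% Rh/Al2O3, EtOAc/EtOH) is then the last step and gives 16 directly. The cost is a greater tendency of the free phenol rings to be hydrogenated, so hydrogen uptake has to be followed closely.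

Further compounds

F1 | step 8 | (S)-1-(4-acetoxy-3,5-dimethoxyphenyl)prop-2-yn-1-yl 2-diazo-3-(3,4-diacetoxyphenyl)-3-oxopropanoate | COc1cc([C@H](C#C)OC(=O)C(=[N+]=[N-])C(=O)c2ccc(OC(C)=O)c(OC(C)=O)c2)cc(OC)c1OC(C)=O
F0 | step 9 | none | none
F2 | step 2 | racemic 4-(1-hydroxyprop-2-yn-1-yl)-2,6-dimethoxyphenyl acetate | COc1cc(C(C#C)O)cc(OC)c1OC(C)=O
F3 | step 2 | (R)-1-(4-acetoxy-3,5-dimethoxyphenyl)prop-2-yn-1-yl acetate | COc1cc([C@@H](C#C)OC(C)=O)cc(OC)c1OC(C)=O
F4 | step 10 | (3R)-6-(3,4-dihydroxyphenyl)-3-(4-hydroxy-3,5-dimethoxyphenyl)-1H,3H-furo[3,4-c]furan-1-one | COc1cc([C@H]2OC(=O)c3c2coc3-c2ccc(O)c(O)c2)cc(OC)c1O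
A1 | alternative 1 | 8-phenylmenthyl furan-3-carboxylate (auxiliary drawn without its configuration here and in A2) | CC1CCC(C(C1)OC(=O)c1ccoc1)C(C)(C)c1ccccc1
A2 | alternative 1 | 8-phenylmenthyl exo-6-(4-acetoxy-3,5-dimethoxyphenyl)-2,7-dioxabicyclo[3.2.0]hept-3-ene-4-carboxylate | CC1CCC(C(C1)OC(=O)C1=CO[C@H]2O[C@H](c3cc(OC)c(OC(C)=O)c(OC)c3)[C@@H]12)C(C)(C)c1ccccc1
A3 | alternative 1 | (3S,3aS)-3-(4-acetoxy-3,5-dimethoxyphenyl)-3a,4-dihydro-1H,3H-furo[3,4-c]furan-1-one | COc1cc([C@H]2OC(=O)C3=COC[C@@H]23)cc(OC)c1OC(C)=O
A4 | alternative 2 | 4-(tert-butyldimethylsilyloxy)-3,5-dimethoxybenzaldehyde | COc1cc(C=O)cc(OC)c1O[Si](C)(C)C(C)(C)C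
A5 | alternative 2 | (E)-4-(tert-butyldimethylsilyloxy)but-2-enal | O=C/C=C/CO[Si](C)(C)C(C)(C)C
A6 | alternative 2 | (4S,5S)-4-[(tert-butyldimethylsilyloxy)methyl]-5-[4-(tert-butyldimethylsilyloxy)-3,5-dimethoxyphenyl]dihydrofuran-2(3H)-one | COc1cc([C@H]2OC(=O)C[C@H]2CO[Si](C)(C)C(C)(C)C)cc(OC)c1O[Si](C)(C)C(C)(C)C
A7 | alternative 3 | [(2R,3R)-3-(4-benzyloxy-3,5-dimethoxyphenyl)oxiran-2-yl]methanol | COc1cc([C@H]2O[C@@H]2CO)cc(OC)c1OCc1ccccc1
A8 | alternative 3 | methyl 3-[3,4-bis(benzyloxy)phenyl]prop-2-ynoate | COC(=O)C#Cc1ccc(OCc2ccccc2)c(OCc2ccccc2)c1
A9 | alternative 3 | (3S,3aS)-3-(4-benzyloxy-3,5-dimethoxyphenyl)-6-[3,4-bis(benzyloxy)phenyl]-3a,4-dihydro-1H,3H-furo[3,4-c]furan-1-one | COc1cc([C@H]2OC(=O)C3=C(c4ccc(OCc5ccccc5)c(OCc5ccccc5)c4)OC[C@@H]23)cc(OC)c1OCc1ccccc1
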